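## Analysis of the target

2-O-Acetylzeylenone has a single carbocycle, a cyclohex-4-en-6-one, and no other ring apart from the two benzoate phenyl groups. The ring is numbered C1 (quaternary carbinol), C2 (CHOAc), C3 (CHOBz), C4=C5 (alkene), C6 (ketone), with C7 the exocyclic CH2OBz on C1. This numbering is kept for every intermediate.

The three stereocentres are contiguous, (1S,2S,3R). The C1 hydroxyl and the C2 acetate are cis, and the C2 acetate and the C3 benzoate are trans.

Four oxygens carry three different acyl patterns next to a free tertiary alcohol, so acyl migration (O3→O2, O2→O6, O7→O1) is a constant risk. The γ-acyloxy enone can also eliminate and aromatise under base.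

The difficulty lies in the quaternary carbinol C1, which sits between a ketone and an acyloxylated carbon and has to be made as one enantiomer. The four ring oxygens must also be told apart.

The strategy rests on one feature. If the C2, C3 and C6 oxygens are removed and a carbonyl is placed at C4, then C1, its hydroxyl and C7 lie on the mirror plane of a cyclohexa-2,5-dienone. Its two enone arms (C2=C3 and C6=C5) are enantiotopic, so oxidising one arm alone makes C1 stereogenic. The C1 hydroxyl can then relay its configuration to C2 and C3.

## Retrosynthetic reasoning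

**13 ⇒ 12.** The C6 carbonyl is taken back to a C6 carbinol. The base-sensitive γ-acyloxy enone then exists only in the last flask, and the forward reaction is a simple allylic alcohol oxidation.

**12 ⇒ 11 ⇒ 10.** The C6 hydroxyl is masked as a silyl ether and the C2–O acetyl bond is cut. In 10 the secondary C2 hydroxyl is the only acylable alcohol, because C1–OH is tertiary and C6–OH is silylated, so the acetate goes on without further protection.

**10 ⇒ 9.** The C3–O(benzoate) bond is cut, leading back to a C2–C3 oxirane cis to C1–OH. Opening at C3 with inversion gives the trans C2/C3 relationship and leaves C2–O cis to C1–O, so one step sets both remaining stereocentres correctly. C3 is the right site because it is allylic and distal to the carbinol, whereas C2 is neopentylic. The forward reaction has to be a clean SN2 opening by benzoate, not an SN2′ opening.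

**9 ⇒ 8.** The oxirane C–O bonds are cut, leaving the C2=C3–C4=C5 diene. The tertiary allylic C1 hydroxyl directs the oxidant to C2=C3 and to its own face, so C1 controls C2 and C3.

**8 ⇒ 7.** The silyl ether is removed to give the cis-diol 7. The ether is needed because a free C6 hydroxyl would direct epoxidation to C4=C5.

**7 ⇒ 5 (through 6).** The diene carbinol is traced to an α,β-epoxy ketone by a Wharton transposition. This moves the oxygen function from C4 (where the dearomatisation places it) to C6 (where the target needs it) and creates the C4=C5 bond, with no change at C1.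

**5 ⇒ 3 (through 4).** The C5–O and C6–O bonds of the oxirane are cut. This is the key disconnection, because 3 is achiral and available in two steps. The forward step must epoxidise one of two enantiotopic enone arms, and once only.

**3 ⇒ 2 ⇒ 1.** The C1–OH bond is cut (hydroxylative dearomatisation of phenol 2), then the ester C–O bond, which leads to 1. C7 and all six ring carbons come from the aromatic starting material.

## Alternatives that were turned down

**Alternative 1: ring contraction of a sugar lactone.**
- Disconnection: the ring bond C1–C6 is cut and the carbocycle is traced to a seven-carbon vinyl lactone A2 from a hexose, with C7 as the lactone carbonyl.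
- Forward key step: enolisation and O-silylation of A2, then a [3,3] shift through a boat transition state (Ireland–Claisen), gives acid A1 with the C1–C6 bond and the C4=C5 alkene.
- For: C2 and C3 come from the chiral pool without doubt. C1 is set by suprafacial chirality transfer from the vinyl-bearing carbon. No enantioselective reagent is needed.
- Against: A1 has C7 as an acid and C6 as a methylene. C7 must be reduced and C6 oxidised at an allylic position in competition with the equally allylic C3–H. An acetonide and a silyl ether must be exchanged for one acetate and two benzoates. The enolate of A2 carries a β-alkoxy leaving group, so elimination competes with silylation. A2 itself needs a long protecting-group sequence.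
- Comparison: this route is stronger on certainty of absolute configuration. The chosen route has about half the steps and has C6 and C7 at the right oxidation level from the outset.

**Alternative 2: Diels–Alder construction.**
- Disconnection: C1–C2 and C5–C6 are cut, giving dienophile A4 (C1, C6, C7) and diene A5 (C2–C5).
- Forward key step: iminium activation of A4 by a chiral binaphthyl-derived primary ammonium salt and exo cycloaddition of A5 give A3 with cis oxygens at C1 and C2.
- For: it is the most convergent plan. The ring, the quaternary centre and the C2 acetate arise in one catalytic step from two achiral pieces.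
- Against: A3 has its alkene at C3=C4, no oxygen at C3 or C6, the benzoate on the tertiary oxygen and C7 as an aldehyde. It needs aldehyde reduction, a 1,2-benzoyl shift, trans oxygenation at C3, an alkene shift to C4=C5 and an allylic oxidation at C6, all beside esters that migrate. Exo and facial selectivity with an acyclic, moderately reactive acetoxydiene are open.
- Comparison: it is equal or better at forming the ring and C1. After the key step of the chosen route, however, every ring carbon already has the oxygen or alkene it needs, whereas here two C–H oxidations remain.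

**Alternative 3: late methylenation of a ring ketone.**
- Disconnection: the exocyclic C1–C7 bond is cut, leaving the enantiopure ring ketone A7.
- Forward key step: a sulfonium methylide adds to the C1 carbonyl of A7 and the betaine closes to the spiro-oxirane A6. Both flanking oxygens (C2, C6) are on one face, so the ylide enters from the other and C7 ends trans to the C2 oxygen. Benzoate would later open the oxirane at C7.
- For: C2 and C3 are fixed beforehand. C1 is set by a clear steric bias. The opening gives the C7 benzoate and the free C1 hydroxyl in one operation.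
- Against: A7 is a β,γ-unsaturated ketone whose C6–H is both allylic and α to the carbonyl, so a basic ylide can enolise it towards conjugation, elimination and aromatisation. C3 and C6 carry the same silyl group although one must become a benzoate and the other a ketone. A7 needs a long chiral-pool sequence.
- Comparison: it is stronger on diastereocontrol at C1, which is substrate-controlled. The chosen route has C7 in place from the aromatic precursor and is much shorter.

Key step: step 3

## Route

Assumption (remark on the chemistry): which enone arm a given tartrate enantiomer selects on a para-quinol cannot be predicted with confidence from the quinone monoketal series. The route is written with whichever enantiomer of diisopropyl tartrate selects the required arm; one calibration run settles the choice.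

"Up" means the face of the C1 hydroxyl.

**Step 1**
Reactants: 1 4-hydroxybenzyl alcohol
Product: 2 4-hydroxybenzyl benzoate
Conditions: PhCO2H (1.05 equiv), PPh3, DIAD, THF, 0 °C → rt
Reagents that add atoms: benzoic acid, O=C(O)c1ccccc1
Why: Mitsunobu esterification: benzoic acid is far more acidic than the phenol, so benzoate and not phenoxide displaces the benzylic oxyphosphonium ion; the near-neutral medium avoids the phenoxide of 2, which would expel benzoate by 1,6-elimination.

**Step 2**
Reactants: 2 4-hydroxybenzyl benzoate
Product: 3 4-hydroxy-4-(benzoyloxymethyl)cyclohexa-2,5-dien-1-one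
Conditions: PhI(OAc)2 (1.1 equiv), MeCN–H2O (4:1), 0 °C
Reagents that add atoms: water, O
Why: Oxidative dearomatisation of a para-substituted phenol with a hypervalent iodine reagent: the phenol oxygen binds iodine and water attacks the para carbon C1 as iodobenzene departs, giving the achiral dienone; the acetic acid released keeps the medium acidic, so the benzoate-expelling phenoxide does not form.

**Step 3**
Reactants: 3 4-hydroxy-4-(benzoyloxymethyl)cyclohexa-2,5-dien-1-one
Product: 5 (1R,5S,6R)-1-(benzoyloxymethyl)-5,6-epoxy-1-hydroxycyclohex-2-en-4-one, via disodium C6-trityldioxy dienolate 4 (not isolated)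
Conditions: Ph3COOH (1.1 equiv), NaN(SiMe3)2 (2.1 equiv), diisopropyl tartrate (1.2 equiv, enantiomer chosen for the configuration of 5), 4 Å molecular sieves, toluene, −60 → −40 °C; aq. NH4Cl
Reagents that add atoms: trityl hydroperoxide, OOC(c1ccccc1)(c1ccccc1)c1ccccc1; NaN(SiMe3)2, C[Si](C)(C)[N-][Si](C)(C)C.[Na+] (sodium ions of 4 only)
Why: Proposed new method: tartrate-mediated nucleophilic epoxidation with Ph3COOH is known for quinone monoketals, where it distinguishes the two faces of one enone, and alkaline peroxides are known to epoxidise para-quinols cis to the hydroxyl, but the choice between the two enantiotopic enone arms of a para-quinol by this reagent has not been shown. Mechanistically it is a Weitz–Scheffer epoxidation: NaN(SiMe3)2 turns the C1 hydroxyl and the hydroperoxide into sodium salts that aggregate with the tartrate, the peroxide oxygen adds to C6 (the β-carbon next to C1) to give dienolate 4, and C5 of 4 then attacks the proximal peroxide oxygen with loss of Ph3CO−. This closure of the oxirane is 3-exo-tet, the breaking O–O bond lying outside the new ring. C5 and C6 are set by substrate control, since the peroxide is delivered from the sodium alkoxide at C1 and therefore to the hydroxyl face, giving the cis-epoxy alcohol. C1 is not altered itself but becomes stereogenic through the choice of arm, and this choice is under reagent control by the chiral tartrate held in the same sodium aggregate. The step needs enantiotopic-group selectivity and a stop at the mono-epoxide; one arm is matched to the reagent, only a slight excess of oxidant is used at low temperature, and any second epoxidation should consume mainly the minor enantiomer (whose remaining arm is the matched one), turning it into an achiral bis-epoxide and raising the enantiomeric purity of 5. The cis relationship also protects 5 later, because the C1 oxygen cannot reach the back side of C6 for a Payne-type migration.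

**Step 4**
Reactants: 5 (1R,5S,6R)-1-(benzoyloxymethyl)-5,6-epoxy-1-hydroxycyclohex-2-en-4-one
Product: 7 (1R,6R)-1-(benzoyloxymethyl)cyclohexa-2,4-diene-1,6-diol, via epoxy hydrazone 6 (not isolated)
Conditions: N2H4·H2O (2 equiv), AcOH (0.2 equiv), MeOH, 0 °C → rt
Reagents that add atoms: hydrazine hydrate, NN.O (its nitrogen atoms are in 6 only and leave as N2)
Why: Wharton transposition: hydrazine condenses with the C4 ketone to give hydrazone 6, N–H deprotonation opens the oxirane at C5–O to form C4=C5 and the C6 alkoxide, and loss of N2 delivers hydrogen to C4; the C6–O bond is never broken, so C6–OH stays cis to C1–OH.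

**Step 5**
Reactants: 7 (1R,6R)-1-(benzoyloxymethyl)cyclohexa-2,4-diene-1,6-diol
Product: 8 (1R,6R)-1-(benzoyloxymethyl)-6-(tert-butyldimethylsilyloxy)cyclohexa-2,4-dien-1-ol
Conditions: TBSCl (1.2 equiv), imidazole, DMF, 0 °C → rt
Reagents that add atoms: tert-butyldimethylsilyl chloride, CC(C)(C)[Si](C)(C)Cl
Why: Silyl ether formation: the secondary allylic C6 hydroxyl reacts while the tertiary C1 hydroxyl does not under these conditions; masking C6–OH removes the only other group that could direct an oxidant to C4=C5, and no stereocentre is touched.

**Step 6**
Reactants: 8 (1R,6R)-1-(benzoyloxymethyl)-6-(tert-butyldimethylsilyloxy)cyclohexa-2,4-dien-1-ol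
Product: 9 (1S,2S,3S,6R)-1-(benzoyloxymethyl)-6-(tert-butyldimethylsilyloxy)-2,3-epoxycyclohex-4-en-1-ol
Conditions: VO(acac)2 (5 mol %), t-BuOOH (1.3 equiv, decane solution), CH2Cl2, 0 °C
Reagents that add atoms: tert-butyl hydroperoxide, CC(C)(C)OO
Why: Vanadium-catalysed hydroxyl-directed epoxidation of an allylic alcohol: the tertiary C1 hydroxyl binds the vanadium peroxide and delivers oxygen to the adjacent C2=C3 bond on its own face, so C2 and C3 are set by C1 (oxirane cis to C1–OH); C4=C5 is only homoallylic to C1–OH and its neighbouring C6 oxygen is silylated.

**Step 7**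
Reactants: 9 (1S,2S,3S,6R)-1-(benzoyloxymethyl)-6-(tert-butyldimethylsilyloxy)-2,3-epoxycyclohex-4-en-1-ol
Product: 10 (1S,2S,3R,6R)-3-(benzoyloxy)-1-(benzoyloxymethyl)-6-(tert-butyldimethylsilyloxy)cyclohex-4-ene-1,2-diol
Conditions: PhCO2H (1.5 equiv), Ti(OiPr)4 (1.5 equiv), CH2Cl2, 0 °C → rt
Reagents that add atoms: benzoic acid, O=C(O)c1ccccc1
Why: Titanium-alkoxide-mediated opening of a 2,3-epoxy alcohol by a carboxylic acid: the C1 alkoxide and the oxirane oxygen bind titanium, and benzoate attacks the distal carbon C3, which is allylic and not neopentylic like C2, from the face opposite the oxirane (SN2, inversion); this gives C3–OBz trans to the freed C2–OH, which stays cis to C1–OH.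

**Step 8**
Reactants: 10 (1S,2S,3R,6R)-3-(benzoyloxy)-1-(benzoyloxymethyl)-6-(tert-butyldimethylsilyloxy)cyclohex-4-ene-1,2-diol
Product: 11 (1S,2S,3R,6R)-2-acetoxy-3-(benzoyloxy)-1-(benzoyloxymethyl)-6-(tert-butyldimethylsilyloxy)cyclohex-4-en-1-ol
Conditions: Ac2O (1.5 equiv), pyridine, DMAP (cat.), CH2Cl2, 0 °C
Reagents that add atoms: acetic anhydride, CC(=O)OC(C)=O
Why: Acylation under nucleophilic catalysis: only the secondary C2 hydroxyl is acetylated, the tertiary C1 hydroxyl being inert at 0 °C; low temperature and a weak base limit benzoyl migration from O3 to O2 before the acetate is in place.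

**Step 9**
Reactants: 11 (1S,2S,3R,6R)-2-acetoxy-3-(benzoyloxy)-1-(benzoyloxymethyl)-6-(tert-butyldimethylsilyloxy)cyclohex-4-en-1-ol
Product: 12 (1R,2S,3R,6R)-2-acetoxy-3-(benzoyloxy)-1-(benzoyloxymethyl)cyclohex-4-ene-1,6-diol
Conditions: HF·pyridine, THF–pyridine, 0 °C → rt
Reagents that add atoms: none
Why: Fluoride-mediated desilylation under weakly acidic conditions, chosen over basic fluoride sources so that the three esters neither migrate (O2→O6 in particular) nor cleave.

**Step 10**
Reactants: 12 (1R,2S,3R,6R)-2-acetoxy-3-(benzoyloxy)-1-(benzoyloxymethyl)cyclohex-4-ene-1,6-diol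
Product: 13 2-O-acetylzeylenone, (1S,2S,3R)-2-acetoxy-3-(benzoyloxy)-1-(benzoyloxymethyl)-1-hydroxycyclohex-4-en-6-one
Conditions: Dess–Martin periodinane (1.3 equiv), CH2Cl2, 0 °C → rt
Reagents that add atoms: none
Why: Dess–Martin oxidation of the secondary allylic alcohol to the enone; the tertiary C1 hydroxyl cannot be oxidised and the non-basic medium avoids elimination from the γ-acyloxy enone, while C1, C2 and C3 are untouched.

## Compound list

1 | 4-hydroxybenzyl alcohol | OCc1ccc(O)cc1 | starting material
2 | 4-hydroxybenzyl benzoate | O=C(OCc1ccc(O)cc1)c1ccccc1 | intermediate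
3 | 4-hydroxy-4-(benzoyloxymethyl)cyclohexa-2,5-dien-1-one (achiral para-quinol) | O=C1C=CC(O)(COC(=O)c2ccccc2)C=C1 | intermediate
4 | disodium salt of the C2=C3–C4(O−)=C5 dienolate with a trityldioxy group at C6 cis to the C1 alkoxide | C1=CC([O-])=C[C@@H](OOC(c2ccccc2)(c2ccccc2)c2ccccc2)[C@]1([O-])COC(=O)c1ccccc1.[Na+].[Na+] | intermediate (not isolated)
5 | (1R,5S,6R)-1-(benzoyloxymethyl)-5,6-epoxy-1-hydroxycyclohex-2-en-4-one (target numbering; oxirane cis to C1–OH) | C1=CC(=O)[C@H]2O[C@H]2[C@]1(O)COC(=O)c1ccccc1 | intermediate
6 | C4 hydrazone of 5 (C=N–NH2 in place of C=O; ring stereocentres as in 5) | C1=CC(=NN)[C@H]2O[C@H]2[C@]1(O)COC(=O)c1ccccc1 | intermediate (not isolated)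
7 | (1R,6R)-1-(benzoyloxymethyl)cyclohexa-2,4-diene-1,6-diol (cis-diol) | C1=CC=C[C@@H](O)[C@]1(O)COC(=O)c1ccccc1 | intermediate
8 | (1R,6R)-1-(benzoyloxymethyl)-6-(tert-butyldimethylsilyloxy)cyclohexa-2,4-dien-1-ol | C1=CC=C[C@@H](O[Si](C)(C)C(C)(C)C)[C@]1(O)COC(=O)c1ccccc1 | intermediate
9 | (1S,2S,3S,6R)-1-(benzoyloxymethyl)-6-(tert-butyldimethylsilyloxy)-2,3-epoxycyclohex-4-en-1-ol (oxirane cis to C1–OH) | C1=C[C@@H](O[Si](C)(C)C(C)(C)C)[C@](O)(COC(=O)c2ccccc2)[C@H]2O[C@@H]12 | intermediate
10 | (1S,2S,3R,6R)-3-(benzoyloxy)-1-(benzoyloxymethyl)-6-(tert-butyldimethylsilyloxy)cyclohex-4-ene-1,2-diol | O[C@H]1[C@H](OC(=O)c2ccccc2)C=C[C@@H](O[Si](C)(C)C(C)(C)C)[C@]1(O)COC(=O)c1ccccc1 | intermediate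
11 | (1S,2S,3R,6R)-2-acetoxy-3-(benzoyloxy)-1-(benzoyloxymethyl)-6-(tert-butyldimethylsilyloxy)cyclohex-4-en-1-ol | CC(=O)O[C@H]1[C@H](OC(=O)c2ccccc2)C=C[C@@H](O[Si](C)(C)C(C)(C)C)[C@]1(O)COC(=O)c1ccccc1 | intermediate
12 | (1R,2S,3R,6R)-2-acetoxy-3-(benzoyloxy)-1-(benzoyloxymethyl)cyclohex-4-ene-1,6-diol | CC(=O)O[C@H]1[C@H](OC(=O)c2ccccc2)C=C[C@@H](O)[C@]1(O)COC(=O)c1ccccc1 | intermediate
13 | 2-O-acetylzeylenone, (1S,2S,3R) | CC(=O)O[C@H]1[C@H](OC(=O)c2ccccc2)C=CC(=O)[C@]1(O)COC(=O)c1ccccc1 | target

## Step count and risk

Total step count: 10. Longest linear sequence: 10 steps (1 → 13); the route is fully linear.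

**Step 3 (key step, proposed new method).**
- What may go wrong: weak discrimination between the two enone arms, since the tartrate sits several bonds from C5/C6 and a tertiary alkoxide may hold the reagent less rigidly than the hydroxyl groups used in the monoketal series. Further epoxidation of the second arm and 1,2-benzoyl transfer from O7 to the C1 alkoxide are also possible. The transfer is disfavoured because the doubly allylic, carbonyl-conjugated quinol alkoxide is the weaker base.
- Fallback (known chemistry, resolution in place of desymmetrisation): it sets out from 3 and returns at 7. Hydroxyl-directed Weitz–Scheffer epoxidation of 3 (t-BuOOH, catalytic DBU, CH2Cl2, 0 °C) should give the racemic cis-epoxy quinol F1. Wharton transposition as in step 4 should give the racemic cis-diene diol F2. Lipase-mediated kinetic resolution (vinyl acetate, immobilised Candida antarctica lipase B, MTBE, 30 °C) is expected, by the usual empirical rule for secondary alcohols with the quaternary C1 as the large substituent, to acetylate the (6R) antipode. This gives (1R,6R)-6-acetoxy-1-(benzoyloxymethyl)cyclohexa-2,4-dien-1-ol F3, which is separated from the unreacted antipode. Alcoholysis of the acetate with the same lipase and n-butanol, which leaves the benzoate alone, returns 7.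

**Step 4.**
- What may go wrong: attack of hydrazine at the wrong sites, namely conjugate addition to the C2=C3 enone with ring closure to a pyrazoline and hydrazinolysis of the primary benzoate. Acid- or heat-induced rearrangement or Diels–Alder dimerisation of the dienol product is also possible.
- Fallback (radical transposition without hydrazine): it sets out from 5 and returns at 7. Luche reduction (NaBH4, CeCl3·7H2O, MeOH, −20 °C) should give the epoxy allylic alcohol F4, mainly with C4–OH cis to the oxirane; this centre is lost again. 1,1'-Thiocarbonyldiimidazole acylates the secondary C4 hydroxyl selectively to the imidazolyl thiocarbonate F5. Bu3SnH with AIBN in toluene at 80 °C generates the C4 radical, which opens the oxirane at C5–O; the C6 alkoxy radical takes hydrogen from the stannane to give 7.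

**Step 7.**
- What may go wrong: loss of regiocontrol in opening the vinyl oxirane. This covers conjugate (SN2′) attack at C5, ionisation to an allyl cation with loss of the trans relationship, a Lewis-acid-triggered 1,2-shift from C1, and transfer of isopropoxide from titanium.
- Fallback (no oxirane opening): it sets out from 8 and returns at 10. Hydrogen-bond-directed dihydroxylation of C2=C3 on the C1–OH face (OsO4·TMEDA, 1 equiv, CH2Cl2, −78 °C, then aqueous NaHSO3) should give the all-cis (1S,2S,3S,6R)-1-(benzoyloxymethyl)-6-(tert-butyldimethylsilyloxy)cyclohex-4-ene-1,2,3-triol F6. Mitsunobu esterification with benzoic acid (PPh3, DIAD, THF, 0 °C) at the allylic and least hindered C3 hydroxyl inverts C3 and gives 10.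

**Step 2.**
- What may go wrong: oxidation at the benzylic carbon instead of para-hydroxylation, by loss of a C7 proton from the cationic intermediate towards a quinone methide. Over-oxidation of the quinol is a second risk.
- Fallback (no cationic intermediate): it sets out from 2 and returns at 3. Dye-sensitised photo-oxygenation (O2, visible light, tetraphenylporphyrin, CH2Cl2–MeOH, 0 °C) adds singlet oxygen para to the hydroxyl to give 4-hydroperoxy-4-(benzoyloxymethyl)cyclohexa-2,5-dien-1-one F7. Reduction with Me2S gives 3.

## Further compounds

F1 | step 3 | racemic 1-(benzoyloxymethyl)-5,6-epoxy-1-hydroxycyclohex-2-en-4-one, oxirane cis to C1–OH (one enantiomer drawn) | C1=CC(=O)[C@H]2O[C@H]2[C@]1(O)COC(=O)c1ccccc1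
F2 | step 3 | racemic cis-1-(benzoyloxymethyl)cyclohexa-2,4-diene-1,6-diol (one enantiomer drawn) | C1=CC=C[C@@H](O)[C@]1(O)COC(=O)c1ccccc1
F3 | step 3 | (1R,6R)-6-acetoxy-1-(benzoyloxymethyl)cyclohexa-2,4-dien-1-ol | C1=CC=C[C@@H](OC(C)=O)[C@]1(O)COC(=O)c1ccccc1
F4 | step 4 | 1-(benzoyloxymethyl)-5,6-epoxycyclohex-2-ene-1,4-diol, C4–OH and oxirane cis to C1–OH | C1=C[C@@H](O)[C@H]2O[C@H]2[C@]1(O)COC(=O)c1ccccc1
F5 | step 4 | O-C4 imidazole-1-carbothioate of F4 | C1=C[C@@H](OC(=S)n2ccnc2)[C@H]2O[C@H]2[C@]1(O)COC(=O)c1ccccc1
F6 | step 7 | (1S,2S,3S,6R)-1-(benzoyloxymethyl)-6-(tert-butyldimethylsilyloxy)cyclohex-4-ene-1,2,3-triol | O[C@H]1[C@@H](O)C=C[C@@H](O[Si](C)(C)C(C)(C)C)[C@]1(O)COC(=O)c1ccccc1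
F7 | step 2 | 4-hydroperoxy-4-(benzoyloxymethyl)cyclohexa-2,5-dien-1-one | O=C1C=CC(OO)(COC(=O)c2ccccc2)C=C1
A1 | alternative 1 | cyclohex-3-ene-1-carboxylic acid with C1,C2-acetonide and C3 tert-butyldimethylsilyl ether | CC1(C)O[C@H]2[C@H](O[Si](C)(C)C(C)(C)C)C=CC[C@]2(O1)C(=O)O
A2 | alternative 1 | 4-O-(tert-butyldimethylsilyl)-6,7-dideoxy-2,3-O-isopropylidene-D-manno-hept-6-enono-1,5-lactone | C=C[C@H]1OC(=O)[C@H]2OC(C)(C)O[C@H]2[C@@H]1O[Si](C)(C)C(C)(C)C
A3 | alternative 2 | 2-acetoxy-1-(benzoyloxy)cyclohex-3-ene-1-carbaldehyde, oxygens cis | CC(=O)O[C@H]1C=CCC[C@]1(OC(=O)c1ccccc1)C=O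
A4 | alternative 2 | 2-(benzoyloxy)acrolein | C=C(OC(=O)c1ccccc1)C=O
A5 | alternative 2 | (E)-buta-1,3-dien-1-yl acetate | CC(=O)O/C=C/C=C
A6 | alternative 3 | spiro-oxirane at C1 with C2 p-methoxybenzyl ether and C3, C6 tert-butyldimethylsilyl ethers, C7 trans to the C2 oxygen | COc1ccc(CO[C@H]2[C@H](O[Si](C)(C)C(C)(C)C)C=C[C@@H](O[Si](C)(C)C(C)(C)C)[C@]23CO3)cc1
A7 | alternative 3 | cyclohex-4-en-1-one with C2 p-methoxybenzyl ether and C3, C6 tert-butyldimethylsilyl ethers, all-trans | COc1ccc(CO[C@H]2[C@H](O[Si](C)(C)C(C)(C)C)C=C[C@@H](O[Si](C)(C)C(C)(C)C)C2=O)cc1
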